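**Strategy.** Everything rests on closing the cyclopentene C1–C5 last, by an intramolecular phosphine-catalysed [3+2] annulation (dictyol locants, listed below). C2–C4 and the C4 methyl carbon C17 are hung as a but-2-ynoate on O6 of a 4-hydroxycyclohept-2-enone that already carries the oxolane. The step exploits that O6 is cis to the C4–C5 bond and within five-ring reach of C17 (O6–C6–C5–C4–C17). The ester therefore becomes a temporary γ-lactone: one operation forms C4–C5, C1–C2 and the C3=C4 alkene and relays C6 to C5 and C1. The cycloheptenone comes from (R)-linalool (C11 bought, C14 by Shi epoxidation, C7 by aminocatalysis, C6 by Felkin control) through ring-closing metathesis.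

Key step: step 10

Remarks: Locants are those of the dictyol skeleton: C1 and C5 ring fusion; C2, C3, C4 cyclopentene with C17 the methyl on C4; C6 carbinol; C7 bears the oxolane; C8, C9; C10 with its methylene carbon C18; oxolane C11(CH3)–C12–C13–C14; C15 = CMe2O. The target is (1R,5R,6S,7R,11R,14R). Assumption: the L-sorbose-derived enantiomer of the Shi ketone is taken as an accessible catalyst.

**Step 1**
Reactants: 1 (R)-(−)-linalool
Product: 3 2-[(2R,5R)-5-ethenyl-5-methyloxolan-2-yl]propan-2-ol, via (3R,6S)-6,7-epoxylinalool 2 (not isolated)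
Conditions: enantiomer of the D-fructose-derived Shi ketone (30 mol %), KHSO5 (Oxone), K2CO3, Bu4NHSO4, MeCN–CH2(OMe)2–aq. Na2B4O7, 0 °C; extractive work-up, then camphorsulfonic acid (10 mol %), CH2Cl2, 0 °C
Reagents that add atoms: potassium peroxymonosulfate (KHSO5) [K+].[O-]S(=O)(=O)OO
Why: Shi asymmetric epoxidation followed by acid-catalysed 5-exo-tet epoxide opening: the chiral dioxirane should epoxidise only the electron-rich trisubstituted alkene and set the epoxide carbon (6S) by reagent control, and the tertiary hydroxyl then opens it with inversion to give the oxolane with C14 (R) next to the purchased C11 (R) centre.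

**Step 2**
Reactants: 3 2-[(2R,5R)-5-ethenyl-5-methyloxolan-2-yl]propan-2-ol
Product: 4 2-[(2R,5R)-5-(2-hydroxyethyl)-5-methyloxolan-2-yl]propan-2-ol
Conditions: 9-BBN (2.5 equiv), THF, 0 °C to rt; then NaOH, H2O2, 0 °C
Reagents that add atoms: hydrogen peroxide OO
Why: Hydroboration–oxidation: the bulky borane adds at the terminal carbon of the vinyl group next to the quaternary centre, so oxidation should give the primary alcohol; no stereocenter is formed.

**Step 3**
Reactants: 4 2-[(2R,5R)-5-(2-hydroxyethyl)-5-methyloxolan-2-yl]propan-2-ol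
Product: 5 2-[(2R,5R)-5-(2-hydroxypropan-2-yl)-2-methyloxolan-2-yl]acetaldehyde
Conditions: TEMPO (10 mol %), PhI(OAc)2, CH2Cl2, rt
Reagents that add atoms: none
Why: Oxoammonium (TEMPO) oxidation selects the primary alcohol and stops at the aldehyde, while the tertiary alcohol cannot be oxidised.

**Step 4**
Reactants: 6 (E)-but-2-enal (crotonaldehyde)
Product: 7 (E)-hexa-1,4-dien-3-ol (racemic)
Conditions: CH2=CHMgBr, THF, −78 °C; aq. NH4Cl
Reagents that add atoms: vinylmagnesium bromide C=C[Mg]Br
Why: Grignard 1,2-addition to the enal gives the bis-allylic alcohol; its racemic carbinol centre is removed in the next step.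

**Step 5**
Reactants: 7 (E)-hexa-1,4-dien-3-ol
Product: 8 (E)-hexa-1,4-dien-3-one
Conditions: MnO2, CH2Cl2, rt
Reagents that add atoms: none
Why: MnO2 oxidation of the doubly allylic alcohol should give the cross-conjugated dienone without touching the alkenes.

**Step 6**
Reactants: 5 2-[(2R,5R)-5-(2-hydroxypropan-2-yl)-2-methyloxolan-2-yl]acetaldehyde; 8 (E)-hexa-1,4-dien-3-one
Product: 9 (2S,6E)-2-[(2R,5R)-5-(2-hydroxypropan-2-yl)-2-methyloxolan-2-yl]-5-oxooct-6-enal
Conditions: (S)-α,α-diphenylprolinol trimethylsilyl ether (20 mol %), ethyl 3,4-dihydroxybenzoate (20 mol %), CHCl3, 4 °C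
Reagents that add atoms: none
Why: Enamine-catalysed Michael addition: the E-enamine of 5 should add to the unsubstituted vinyl terminus of 8 from the face opposite the diaryl(silyloxy)methyl group of the catalyst, which sets C7 (2S in 9) by catalyst control, while the catechol co-catalyst activates the enone by hydrogen bonding.

**Step 7**
Reactants: 9 (2S,6E)-2-[(2R,5R)-5-(2-hydroxypropan-2-yl)-2-methyloxolan-2-yl]-5-oxooct-6-enal
Product: 10 (2E,7R,8S)-8-hydroxy-7-[(2R,5R)-5-(2-hydroxypropan-2-yl)-2-methyloxolan-2-yl]deca-2,9-dien-4-one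
Conditions: CrCl2 (4 equiv), NiCl2 (2 mol %), vinyl bromide, DMF, rt
Reagents that add atoms: vinyl bromide C=CBr
Why: Nozaki–Hiyama–Kishi reaction: the vinyl species on trivalent chromium adds to the aldehyde and leaves the enone alone, and Felkin–Anh approach anti to the quaternary oxolane carbon should set C6 (8S in 10), the relationship that becomes cis on the ring.

**Step 8**
Reactants: 10 (2E,7R,8S)-8-hydroxy-7-[(2R,5R)-5-(2-hydroxypropan-2-yl)-2-methyloxolan-2-yl]deca-2,9-dien-4-one
Product: 11 (4S,5R)-4-hydroxy-5-[(2R,5R)-5-(2-hydroxypropan-2-yl)-2-methyloxolan-2-yl]cyclohept-2-en-1-one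
Conditions: second-generation Grubbs catalyst (5 mol %), CH2Cl2 (5 mM), 40 °C
Reagents that add atoms: none
Why: Ring-closing metathesis: the catalyst loads on the terminal vinyl group and closes onto the propenyl ketone with loss of propene, which should give the seven-membered Z-enone with both stereocenters untouched.

**Step 9**
Reactants: 11 (4S,5R)-4-hydroxy-5-[(2R,5R)-5-(2-hydroxypropan-2-yl)-2-methyloxolan-2-yl]cyclohept-2-en-1-one; 12 but-2-ynoic acid
Product: 13 (1S,7R)-7-[(2R,5R)-5-(2-hydroxypropan-2-yl)-2-methyloxolan-2-yl]-4-oxocyclohept-2-en-1-yl but-2-ynoate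
Conditions: DCC, DMAP (10 mol %), CH2Cl2, 0 °C
Reagents that add atoms: none
Why: Steglich esterification should acylate the secondary allylic hydroxyl at O6 while the hindered tertiary hydroxyl does not react; C6 keeps its configuration.

**Step 10**
Reactants: 13 (1S,7R)-7-[(2R,5R)-5-(2-hydroxypropan-2-yl)-2-methyloxolan-2-yl]-4-oxocyclohept-2-en-1-yl but-2-ynoate
Product: 14 tricyclic keto lactone (1R,5R,6S,7R,11R,14R): cis-fused cyclopenta-cycloheptan-10-one with the C3=C4 alkene, C17 as a lactone carbonyl closed onto O6, and the oxolane (free C15 hydroxyl) on C7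
Conditions: PBu3 (20 mol %), toluene (0.02 M), rt to 60 °C
Reagents that add atoms: none
Why: PBu3 adds to C3 of the ynoate and, after a proton shift from the C2 methyl group, gives the allylic phosphonium dienolate (a 1,3-dipole); its α-carbon C4 adds to the enone β-carbon C5 (5-exo-trig, closing the temporary γ-lactone), the resulting C10 enolate attacks the vinylphosphonium terminus C2 through C1 (5-endo-trig Michael closure of the cyclopentene), and proton transfer with loss of PBu3 leaves the C3=C4 alkene conjugated to C17=O. The closest known reactions are the intramolecular forms of the Lu allenoate/alkynoate–alkene [3+2] annulation (carbon-tethered ynoate–enones, and ester-tethered allenoates that give cyclopentene-fused lactones). C5 is set by the tether: the three-atom link C6–O–C17 can only reach the enone face that carries O6, so C4 ends up cis to O6; C1 is set in the second closure, which from that face can only give the cis-fused five-membered ring. The step needs α- rather than γ-attack of the dipole and C5 rather than C1 as acceptor: α-attack gives a five-membered lactone where γ-attack would need a seven-membered one, and C5 is the β-carbon of the enone. Dilution should suppress intermolecular annulation, and the tertiary C15 hydroxyl is too hindered to add to the ynoate.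

**Step 11**
Reactants: 14 tricyclic keto lactone
Product: 15 methylene lactone (1R,5R,6S,7R,11R,14R): as 14 with C10=C18H2 in place of the ketone
Conditions: Zn, CH2Br2, TiCl4, THF, 0 °C (aged reagent); then 14, CH2Cl2, rt
Reagents that add atoms: dibromomethane BrCBr
Why: Lombardo (Takai-type) methylenation: the non-basic zinc–titanium gem-dimetal reagent should convert the C10 ketone into the exocyclic methylene without epimerising C1 and without attacking the lactone.

**Step 12**
Reactants: 15 methylene lactone
Product: 16 triol (1R,5R,6S,7R,11R,14R): 17-hydroxy-15-O-deacetyl derivative of the target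
Conditions: i-Bu2AlH (5 equiv), CH2Cl2, −78 to 0 °C; aq. KNaC4H4O6
Reagents that add atoms: none
Why: i-Bu2AlH reduces the unsaturated lactone by 1,2-hydride addition through the lactol to the primary allylic alcohol at C17 and frees the C6 hydroxyl; the alkenes are untouched.

**Step 13**
Reactants: 16 triol
Product: 17 triacetate: 17-acetoxy-6-O-acetyl derivative of the target
Conditions: Ac2O, Et3N, DMAP, CH2Cl2, 35 °C, prolonged
Reagents that add atoms: acetic anhydride CC(=O)OC(C)=O
Why: DMAP-catalysed acetylation (acyl-pyridinium transfer) should esterify the primary allylic, the secondary and, more slowly, the tertiary hydroxyl, which installs the C15 acetate of the target and the allylic leaving group at C17 in one operation.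

**Step 14**
Reactants: 17 triacetate
Product: 18 6-O-acetyl derivative of the target
Conditions: Pd(PPh3)4 (5 mol %), NaBH4, THF, 0 °C to rt
Reagents that add atoms: none
Why: Palladium-catalysed allylic hydrogenolysis (Tsuji–Trost ionisation by zerovalent palladium, then hydride transfer from borohydride to the less substituted allyl terminus): only the allylic C17 acetate ionises, and hydride delivery at C17 should leave the C3=C4 alkene in place and a methyl group on C4.

**Step 15**
Reactants: 18 6-O-acetyl derivative of the target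
Product: 19 target
Conditions: K2CO3 (0.3 equiv), MeOH, 0 °C
Reagents that add atoms: none
Why: Chemoselective base-catalysed methanolysis (transesterification): the secondary C6 acetate should be cleaved far faster than the tertiary C15 acetate, whose carbonyl is shielded by the geminal methyl groups, so the monoacetate results.

**Compound list**

1 | (R)-(−)-linalool, (3R)-3,7-dimethylocta-1,6-dien-3-ol | C=C[C@](C)(O)CCC=C(C)C | starting material
2 | (3R,6S)-6,7-epoxylinalool, (3R)-5-[(2S)-3,3-dimethyloxiran-2-yl]-3-methylpent-1-en-3-ol | C=C[C@](C)(O)CC[C@@H]1OC1(C)C | intermediate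
3 | 2-[(2R,5R)-5-ethenyl-5-methyloxolan-2-yl]propan-2-ol | C=C[C@@]1(C)CC[C@H](C(C)(C)O)O1 | intermediate
4 | 2-[(2R,5R)-5-(2-hydroxyethyl)-5-methyloxolan-2-yl]propan-2-ol | OCC[C@@]1(C)CC[C@H](C(C)(C)O)O1 | intermediate
5 | 2-[(2R,5R)-5-(2-hydroxypropan-2-yl)-2-methyloxolan-2-yl]acetaldehyde | O=CC[C@@]1(C)CC[C@H](C(C)(C)O)O1 | intermediate
6 | (E)-but-2-enal | C/C=C/C=O | starting material
7 | (E)-hexa-1,4-dien-3-ol (racemic) | C/C=C/C(O)C=C | intermediate
8 | (E)-hexa-1,4-dien-3-one | C/C=C/C(=O)C=C | intermediate
9 | (2S,6E)-2-[(2R,5R)-5-(2-hydroxypropan-2-yl)-2-methyloxolan-2-yl]-5-oxooct-6-enal | C/C=C/C(=O)CC[C@@H]([C@@]1(C)CC[C@H](C(C)(C)O)O1)C=O | intermediate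
10 | (2E,7R,8S)-8-hydroxy-7-[(2R,5R)-5-(2-hydroxypropan-2-yl)-2-methyloxolan-2-yl]deca-2,9-dien-4-one | C/C=C/C(=O)CC[C@@H]([C@@]1(C)CC[C@H](C(C)(C)O)O1)[C@@H](O)C=C | intermediate
11 | (4S,5R)-4-hydroxy-5-[(2R,5R)-5-(2-hydroxypropan-2-yl)-2-methyloxolan-2-yl]cyclohept-2-en-1-one | O=C1CC[C@@H]([C@@]2(C)CC[C@H](C(C)(C)O)O2)[C@@H](O)C=C1 | intermediate
12 | but-2-ynoic acid | CC#CC(=O)O | starting material
13 | (1S,7R)-7-[(2R,5R)-5-(2-hydroxypropan-2-yl)-2-methyloxolan-2-yl]-4-oxocyclohept-2-en-1-yl but-2-ynoate | O=C1CC[C@@H]([C@@]2(C)CC[C@H](C(C)(C)O)O2)[C@@H](OC(=O)C#CC)C=C1 | intermediate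
14 | tricyclic keto lactone (1R,5R,6S,7R,11R,14R): C10 ketone, C3=C4 alkene, C17 lactone carbonyl on O6, free C15 hydroxyl | O=C1CC[C@@H]([C@@]2(C)CC[C@H](C(C)(C)O)O2)[C@H]3OC(=O)C4=CC[C@@H]1[C@@H]34 | intermediate
15 | methylene lactone (1R,5R,6S,7R,11R,14R): as 14 with C10=CH2 | C=C1CC[C@@H]([C@@]2(C)CC[C@H](C(C)(C)O)O2)[C@H]3OC(=O)C4=CC[C@@H]1[C@@H]34 | intermediate
16 | triol: 17-hydroxy-15-O-deacetyl derivative of the target | C=C1CC[C@@H]([C@@]2(C)CC[C@H](C(C)(C)O)O2)[C@@H](O)[C@H]2C(CO)=CC[C@@H]12 | intermediate
17 | triacetate: 17-acetoxy-6-O-acetyl derivative of the target | C=C1CC[C@@H]([C@@]2(C)CC[C@H](C(C)(C)OC(C)=O)O2)[C@@H](OC(C)=O)[C@H]2C(COC(C)=O)=CC[C@@H]12 | intermediate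
18 | 6-O-acetyl derivative of the target | C=C1CC[C@@H]([C@@]2(C)CC[C@H](C(C)(C)OC(C)=O)O2)[C@@H](OC(C)=O)[C@H]2C(C)=CC[C@@H]12 | intermediate
19 | target (1R,5R,6S,7R,11R,14R) | C=C1CC[C@@H]([C@@]2(C)CC[C@H](C(C)(C)OC(C)=O)O2)[C@@H](O)[C@H]2C(C)=CC[C@@H]12 | target

**Step count.** Total: 15 steps. Longest linear sequence: 13 steps (steps 1–3 and 6–15, from 1).

**Steps most likely to fail**

Step 10 (key step). The phosphonium dienolate may oligomerise, or the sequence may stall after the first Michael addition, because the second closure has to place an alkene at the carbon shared by two five-membered rings. The fallback sets out from 11 and comes back at 14; it makes the same two bonds by a base-mediated Michael-initiated ring closure. 11 is acylated with 4-bromo-3-oxobutanoyl bromide (from diketene and Br2, CH2Cl2, −30 °C, used at once; pyridine) to the 4-bromoacetoacetate of 11 F1. K2CO3 in MeCN lets C4 of the β-keto ester add to C5 through the same lactone tether, and the C10 enolate then displaces bromide at C2, to give the cyclopentanone-fused diketo lactone F2. NaH and PhNTf2 (THF, 0 °C) convert the β-keto lactone into the enol triflate F3. Reduction of the triflate (Pd(OAc)2, PPh3, HCO2H, Bu3N, DMF, 60 °C) gives 14.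

Step 6. Enamine formation at the neopentyl-type aldehyde may be slow, and the enamine may open the oxolane by β-elimination, which would cost conversion and the C11 centre. The fallback sets out from 5 and comes back at 9; it uses auxiliary-controlled azaenolate alkylation. Condensation of 5 with (R)-1-amino-2-(methoxymethyl)pyrrolidine gives the RAMP hydrazone F4. The dienone 8 is converted with Me3SiI and ethylene glycol into 2-(2-iodoethyl)-2-[(E)-prop-1-en-1-yl]-1,3-dioxolane F5. Deprotonation of F4 (LiN(i-Pr)2, 2.2 equiv, THF, 0 °C) and alkylation with F5 at −100 °C gives the alkylated hydrazone F6. Two-phase hydrolysis with aqueous oxalic acid removes the auxiliary and the ketal and gives 9.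

Step 7. Chelation between the aldehyde and the oxolane oxygen may compete with the Felkin–Anh mode and erode facial selectivity. The fallback sets out from 9 and comes back at 13; it aims at the other epimer and inverts it later. The addition is run under chelation control (CH2=CHZnBr, MgBr2·OEt2, CH2Cl2, −78 °C; the organozinc leaves the enone alone) to give the (8R) epimer of 10 F7. Ring-closing metathesis as in step 8 gives the (4R) epimer of 11 F8. Esterification of F8 with 12 under Mitsunobu conditions (PPh3, DIAD, THF, 0 °C) inverts C6 and gives 13.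

**Further compounds**

F1 | step 10 | (1S,7R)-7-[(2R,5R)-5-(2-hydroxypropan-2-yl)-2-methyloxolan-2-yl]-4-oxocyclohept-2-en-1-yl 4-bromo-3-oxobutanoate | O=C1CC[C@@H]([C@@]2(C)CC[C@H](C(C)(C)O)O2)[C@@H](OC(=O)CC(=O)CBr)C=C1
F2 | step 10 | cyclopentanone-fused diketo lactone (C3 and C10 ketones, C17 lactone on O6, H4 cis to H5) | O=C1CC[C@@H]([C@@]2(C)CC[C@H](C(C)(C)O)O2)[C@H]3OC(=O)[C@H]4C(=O)C[C@@H]1[C@@H]34
F3 | step 10 | enol triflate of F2 (C3 triflate, C3=C4 alkene) | O=C1CC[C@@H]([C@@]2(C)CC[C@H](C(C)(C)O)O2)[C@H]3OC(=O)C4=C(OS(=O)(=O)C(F)(F)F)C[C@@H]1[C@@H]34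
F4 | step 6 | RAMP hydrazone of 5 | COC[C@H]1CCCN1/N=C/C[C@@]2(C)CC[C@H](C(C)(C)O)O2
F5 | step 6 | 2-(2-iodoethyl)-2-[(E)-prop-1-en-1-yl]-1,3-dioxolane | C/C=C/C1(CCI)OCCO1
F6 | step 6 | alkylated RAMP hydrazone (C7 as in 9, ketone masked as dioxolane) | COC[C@H]1CCCN1/N=C/[C@@H](CCC2(/C=C/C)OCCO2)[C@@]3(C)CC[C@H](C(C)(C)O)O3
F7 | step 7 | (2E,7R,8R)-8-hydroxy-7-[(2R,5R)-5-(2-hydroxypropan-2-yl)-2-methyloxolan-2-yl]deca-2,9-dien-4-one | C/C=C/C(=O)CC[C@@H]([C@@]1(C)CC[C@H](C(C)(C)O)O1)[C@H](O)C=C
F8 | step 7 | (4R,5R)-4-hydroxy-5-[(2R,5R)-5-(2-hydroxypropan-2-yl)-2-methyloxolan-2-yl]cyclohept-2-en-1-one | O=C1CC[C@@H]([C@@]2(C)CC[C@H](C(C)(C)O)O2)[C@H](O)C=C1
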